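## Retrosynthetic overview

1. Target ⇐ bis-silyl ether by one final desilylation; the hindered aryl ester is already in place.
2. 2H-pyran ring ⇐ oxa-6π electrocyclisation of a (Z)-dienone, made by dehydrogenating a 1,5-diketone that carries an exocyclic methylene.
3. Side-chain C–C bond of that diketone ⇐ [3,3] ketal-Claisen rearrangement of a Morita–Baylis–Hillman alcohol with 2-methoxypenta-1,3-diene.
4. Tertiary ester ⇐ enone α-ketol + silyl-protected 4-hydroxy-2-methoxy-6-methylbenzoyl chloride (acylium conditions).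
5. Enone with both stereocentres ⇐ (R)-carvone (anti epoxidation, trans-diaxial hydrolysis, dealkenylation). Ring order: carbocycle and arene are bought, the pyran ring is formed last.

Assumption: acid-catalysed opening of carvone oxide is taken to follow the same trans-diaxial course at the tertiary carbon as its known LiCl/TFA chlorohydrin formation (inversion at the methyl-bearing carbon, retention at the other). On that basis (R)-carvone leads to the (6R,7S) target. This is a paper design; no step has been run.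

## Route

Step 1
Reactants: 1 (R)-(−)-carvone
Product: 2 (1R,4R,6R)-1-methyl-4-(prop-1-en-2-yl)-7-oxabicyclo[4.1.0]heptan-2-one
Conditions: 30% aq. H2O2, NaOH (cat.), MeOH, 0 °C
Reagents that add atoms: hydrogen peroxide, OO
Why: Weitz–Scheffer nucleophilic epoxidation in which hydroperoxide adds axially to the β-carbon anti to the equatorial isopropenyl group, so the bought stereocentre sets both epoxide carbons.

Step 2
Reactants: 2 (1R,4R,6R)-1-methyl-4-(prop-1-en-2-yl)-7-oxabicyclo[4.1.0]heptan-2-one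
Product: 3 (2S,3R,5R)-2,3-dihydroxy-2-methyl-5-(prop-1-en-2-yl)cyclohexan-1-one
Conditions: HClO4 (cat.), THF/H2O, 23 °C
Reagents that add atoms: water, O
Why: Acid-catalysed trans-diaxial (Fürst–Plattner) epoxide opening in which water enters the tertiary carbon with inversion while the C-3 oxygen keeps its configuration, giving the trans-diol with tertiary OH syn and secondary OH anti to the isopropenyl group.

Step 3
Reactants: 3 (2S,3R,5R)-2,3-dihydroxy-2-methyl-5-(prop-1-en-2-yl)cyclohexan-1-one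
Product: 4 (2S,3R,5R)-3-[(tert-butyldimethylsilyl)oxy]-2-hydroxy-2-methyl-5-(prop-1-en-2-yl)cyclohexan-1-one
Conditions: TBSOTf (1.1 equiv), 2,6-lutidine, CH2Cl2, −78 °C
Reagents that add atoms: tert-butyldimethylsilyl triflate, CC(C)(C)[Si](C)(C)OS(=O)(=O)C(F)(F)F
Why: Chemoselective silylation of the secondary alcohol over the hindered, less nucleophilic tertiary α-ketol hydroxyl, with no stereocentre touched.

Step 4
Reactants: 4 (2S,3R,5R)-3-[(tert-butyldimethylsilyl)oxy]-2-hydroxy-2-methyl-5-(prop-1-en-2-yl)cyclohexan-1-one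
Product: 6 (5R,6S)-5-[(tert-butyldimethylsilyl)oxy]-6-hydroxy-6-methylcyclohex-2-en-1-one, via methoxy hydroperoxide 5 (not isolated)
Conditions: O3, MeOH/CH2Cl2, −78 °C; then Cu(OAc)2·H2O (2 equiv), FeSO4·7H2O (1.2 equiv), −20 → 23 °C
Reagents that add atoms: none
Why: Ozonolysis in methanol followed by Schreiber fragmentation, in which divalent iron cleaves the O–O bond, β-scission expels methyl acetate and divalent copper oxidises the ring radical to the conjugated enone, removing the controlling isopropenyl centre without touching the two carbinol centres.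

Step 5
Reactants: 7 2,4-dihydroxy-6-methylbenzaldehyde
Product: 8 2-hydroxy-6-methyl-4-[(triisopropylsilyl)oxy]benzaldehyde
Conditions: TIPSCl (1.05 equiv), imidazole, CH2Cl2, 0 °C
Reagents that add atoms: triisopropylsilyl chloride, CC(C)[Si](Cl)(C(C)C)C(C)C
Why: Regioselective silylation of the 4-hydroxyl, because the 2-hydroxyl is deactivated by its hydrogen bond to the aldehyde.

Step 6
Reactants: 8 2-hydroxy-6-methyl-4-[(triisopropylsilyl)oxy]benzaldehyde
Product: 9 2-methoxy-6-methyl-4-[(triisopropylsilyl)oxy]benzaldehyde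
Conditions: MeI, K2CO3, acetone, 40 °C
Reagents that add atoms: iodomethane, CI
Why: Williamson O-methylation of the only remaining phenol under conditions mild enough for the aryl triisopropylsilyl ether.

Step 7
Reactants: 9 2-methoxy-6-methyl-4-[(triisopropylsilyl)oxy]benzaldehyde
Product: 10 2-methoxy-6-methyl-4-[(triisopropylsilyl)oxy]benzoic acid
Conditions: NaClO2, NaH2PO4, 2-methyl-2-butene, t-BuOH/H2O, 23 °C
Reagents that add atoms: sodium chlorite NaClO2, [Na+].[O-]Cl=O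
Why: Pinnick oxidation converts the aldehyde to the acid without affecting the silyl ether or the electron-rich ring, since the alkene scavenges hypochlorous acid.

Step 8
Reactants: 6 (5R,6S)-5-[(tert-butyldimethylsilyl)oxy]-6-hydroxy-6-methylcyclohex-2-en-1-one; 10 2-methoxy-6-methyl-4-[(triisopropylsilyl)oxy]benzoic acid
Product: 12 (1S,6R)-6-[(tert-butyldimethylsilyl)oxy]-1-methyl-2-oxocyclohex-3-en-1-yl 2-methoxy-6-methyl-4-[(triisopropylsilyl)oxy]benzoate, via acid chloride 11 (not isolated)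
Conditions: 10, 1-chloro-N,N,2-trimethylprop-1-en-1-amine, CH2Cl2, 0 → 23 °C; then 6, AgOTf, 2,6-di-tert-butyl-4-methylpyridine, CH2Cl2, −40 → 23 °C
Reagents that add atoms: none
Why: O-acylation through an acylium ion (aroyl triflate) stabilised by the ortho and para oxygen donors, which is small and reactive enough to reach the hindered tertiary oxygen; the C–O stereocentre is not involved.

Step 9
Reactants: 12 (1S,6R)-6-[(tert-butyldimethylsilyl)oxy]-1-methyl-2-oxocyclohex-3-en-1-yl 2-methoxy-6-methyl-4-[(triisopropylsilyl)oxy]benzoate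
Product: 13 (1S,6R)-6-[(tert-butyldimethylsilyl)oxy]-3-(hydroxymethyl)-1-methyl-2-oxocyclohex-3-en-1-yl 2-methoxy-6-methyl-4-[(triisopropylsilyl)oxy]benzoate
Conditions: 37% aq. HCHO, DMAP (0.3 equiv), THF, 23 °C
Reagents that add atoms: formaldehyde, C=O
Why: Morita–Baylis–Hillman hydroxymethylation of the β-unsubstituted cyclohexenone at its α-carbon, under base too weak to trigger γ-deprotonation and loss of the silyloxy group.

Step 10
Reactants: 14 methyl (E)-but-2-enoate
Product: 15 (E)-2-methoxypenta-1,3-diene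
Conditions: Cp2TiMe2 (2 equiv), THF, 65 °C, dark
Reagents that add atoms: dimethyltitanocene Cp2TiMe2, C[Ti](C)(C1C=CC=C1)C1C=CC=C1
Why: Petasis methylenation converts the ester carbonyl into the methyl enol ether and leaves the (E)-alkene intact.

Step 11
Reactants: 13 (1S,6R)-6-[(tert-butyldimethylsilyl)oxy]-3-(hydroxymethyl)-1-methyl-2-oxocyclohex-3-en-1-yl 2-methoxy-6-methyl-4-[(triisopropylsilyl)oxy]benzoate; 15 (E)-2-methoxypenta-1,3-diene
Product: 17 (1S,6R)-6-[(tert-butyldimethylsilyl)oxy]-1-methyl-3-methylidene-2-oxo-4-[(3E)-2-oxopent-3-en-1-yl]cyclohexyl 2-methoxy-6-methyl-4-[(triisopropylsilyl)oxy]benzoate (both C-4 epimers), via allyl dienyl ether 16 (not isolated)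
Conditions: 15 (3 equiv), PPTS (5 mol %), toluene, 0 → 23 °C; then dilute to 0.02 M, 110 °C, sealed tube
Reagents that add atoms: none
Why: Saucy–Marbet (ketal) Claisen rearrangement in which acid-catalysed exchange gives the allyl vinyl ether and an irreversible chair [3,3] shift forms the ring–side-chain C–C bond while transposing the alkene to the exocyclic methylene; the new C-4 centre forms as a mixture and is erased in the next step.

Step 12
Reactants: 17 (1S,6R)-6-[(tert-butyldimethylsilyl)oxy]-1-methyl-3-methylidene-2-oxo-4-[(3E)-2-oxopent-3-en-1-yl]cyclohexyl 2-methoxy-6-methyl-4-[(triisopropylsilyl)oxy]benzoate (both C-4 epimers)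
Product: 19 (6R,7S)-6-[(tert-butyldimethylsilyl)oxy]-7-methyl-8-oxo-3-[(E)-prop-1-en-1-yl]-5,6,7,8-tetrahydro-1H-isochromen-7-yl 2-methoxy-6-methyl-4-[(triisopropylsilyl)oxy]benzoate, via Z-dienone 18 (not isolated)
Conditions: IBX (3 equiv), 4-methoxypyridine N-oxide (3 equiv), DMSO, 25 → 45 °C
Reagents that add atoms: none
Why: IBX dehydrogenation at the only enolisable ketone α-CH2 gives the cross-conjugated dienone, whose (Z)-isomer (the (E)-isomer equilibrating through its dienol) closes by thermal disrotatory oxa-6π electrocyclisation onto the exocyclic methylene to give the doubly vinylogous ester 2H-pyran, with C-6 and C-7 untouched.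

Step 13
Reactants: 19 (6R,7S)-6-[(tert-butyldimethylsilyl)oxy]-7-methyl-8-oxo-3-[(E)-prop-1-en-1-yl]-5,6,7,8-tetrahydro-1H-isochromen-7-yl 2-methoxy-6-methyl-4-[(triisopropylsilyl)oxy]benzoate
Product: 20 (6R,7S)-6-hydroxy-7-methyl-8-oxo-3-[(E)-prop-1-en-1-yl]-5,6,7,8-tetrahydro-1H-isochromen-7-yl 4-hydroxy-2-methoxy-6-methylbenzoate (CNP0187389.3)
Conditions: TBAF/AcOH (1:1, 4 equiv), THF, 0 → 23 °C
Reagents that add atoms: none
Why: Fluoride desilylation removes both silyl ethers in one operation, with acetic acid buffering to suppress acyl migration, retro-aldol cleavage and opening of the dienyl ether.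

## Compound list

1 | (R)-(−)-carvone | O=C1C(C)=CC[C@@H](C(C)=C)C1 | starting material
2 | (1R,4R,6R)-1-methyl-4-(prop-1-en-2-yl)-7-oxabicyclo[4.1.0]heptan-2-one | O=C1[C@]2(C)O[C@@H]2C[C@@H](C(C)=C)C1 | intermediate
3 | (2S,3R,5R)-2,3-dihydroxy-2-methyl-5-(prop-1-en-2-yl)cyclohexan-1-one | O=C1[C@@](C)(O)[C@H](O)C[C@@H](C(C)=C)C1 | intermediate
4 | (2S,3R,5R)-3-[(tert-butyldimethylsilyl)oxy]-2-hydroxy-2-methyl-5-(prop-1-en-2-yl)cyclohexan-1-one | O=C1[C@@](C)(O)[C@H](O[Si](C)(C)C(C)(C)C)C[C@@H](C(C)=C)C1 | intermediate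
5 | (2S,3R,5R)-3-[(tert-butyldimethylsilyl)oxy]-2-hydroxy-5-(1-hydroperoxy-1-methoxyethyl)-2-methylcyclohexan-1-one (epimers at the peroxyketal carbon) | O=C1[C@@](C)(O)[C@H](O[Si](C)(C)C(C)(C)C)C[C@@H](C(C)(OC)OO)C1 | intermediate
6 | (5R,6S)-5-[(tert-butyldimethylsilyl)oxy]-6-hydroxy-6-methylcyclohex-2-en-1-one | O=C1[C@@](C)(O)[C@H](O[Si](C)(C)C(C)(C)C)CC=C1 | intermediate
7 | 2,4-dihydroxy-6-methylbenzaldehyde | O=Cc1c(C)cc(O)cc1O | starting material
8 | 2-hydroxy-6-methyl-4-[(triisopropylsilyl)oxy]benzaldehyde | O=Cc1c(C)cc(O[Si](C(C)C)(C(C)C)C(C)C)cc1O | intermediate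
9 | 2-methoxy-6-methyl-4-[(triisopropylsilyl)oxy]benzaldehyde | O=Cc1c(C)cc(O[Si](C(C)C)(C(C)C)C(C)C)cc1OC | intermediate
10 | 2-methoxy-6-methyl-4-[(triisopropylsilyl)oxy]benzoic acid | OC(=O)c1c(C)cc(O[Si](C(C)C)(C(C)C)C(C)C)cc1OC | intermediate
11 | 2-methoxy-6-methyl-4-[(triisopropylsilyl)oxy]benzoyl chloride | ClC(=O)c1c(C)cc(O[Si](C(C)C)(C(C)C)C(C)C)cc1OC | intermediate
12 | (1S,6R)-6-[(tert-butyldimethylsilyl)oxy]-1-methyl-2-oxocyclohex-3-en-1-yl 2-methoxy-6-methyl-4-[(triisopropylsilyl)oxy]benzoate | O=C1[C@@](C)(OC(=O)c2c(C)cc(O[Si](C(C)C)(C(C)C)C(C)C)cc2OC)[C@H](O[Si](C)(C)C(C)(C)C)CC=C1 | intermediate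
13 | (1S,6R)-6-[(tert-butyldimethylsilyl)oxy]-3-(hydroxymethyl)-1-methyl-2-oxocyclohex-3-en-1-yl 2-methoxy-6-methyl-4-[(triisopropylsilyl)oxy]benzoate | O=C1[C@@](C)(OC(=O)c2c(C)cc(O[Si](C(C)C)(C(C)C)C(C)C)cc2OC)[C@H](O[Si](C)(C)C(C)(C)C)CC=C1CO | intermediate
14 | methyl (E)-but-2-enoate (methyl crotonate) | C/C=C/C(=O)OC | starting material
15 | (E)-2-methoxypenta-1,3-diene | C=C(OC)/C=C/C | intermediate
16 | (1S,6R)-6-[(tert-butyldimethylsilyl)oxy]-1-methyl-2-oxo-3-({[(3E)-penta-1,3-dien-2-yl]oxy}methyl)cyclohex-3-en-1-yl 2-methoxy-6-methyl-4-[(triisopropylsilyl)oxy]benzoate | O=C1[C@@](C)(OC(=O)c2c(C)cc(O[Si](C(C)C)(C(C)C)C(C)C)cc2OC)[C@H](O[Si](C)(C)C(C)(C)C)CC=C1COC(=C)/C=C/C | intermediate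
17 | (1S,6R)-6-[(tert-butyldimethylsilyl)oxy]-1-methyl-3-methylidene-2-oxo-4-[(3E)-2-oxopent-3-en-1-yl]cyclohexyl 2-methoxy-6-methyl-4-[(triisopropylsilyl)oxy]benzoate (both C-4 epimers) | O=C1[C@@](C)(OC(=O)c2c(C)cc(O[Si](C(C)C)(C(C)C)C(C)C)cc2OC)[C@H](O[Si](C)(C)C(C)(C)C)CC(CC(=O)/C=C/C)C1=C | intermediate
18 | (1S,6R)-6-[(tert-butyldimethylsilyl)oxy]-1-methyl-3-methylidene-2-oxo-4-[(1Z,3E)-2-oxopent-3-en-1-ylidene]cyclohexyl 2-methoxy-6-methyl-4-[(triisopropylsilyl)oxy]benzoate | O=C1[C@@](C)(OC(=O)c2c(C)cc(O[Si](C(C)C)(C(C)C)C(C)C)cc2OC)[C@H](O[Si](C)(C)C(C)(C)C)C/C(=C/C(=O)/C=C/C)C1=C | intermediate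
19 | (6R,7S)-6-[(tert-butyldimethylsilyl)oxy]-7-methyl-8-oxo-3-[(E)-prop-1-en-1-yl]-5,6,7,8-tetrahydro-1H-isochromen-7-yl 2-methoxy-6-methyl-4-[(triisopropylsilyl)oxy]benzoate | C/C=C/C1=CC2=C(CO1)C(=O)[C@@](C)(OC(=O)c1c(C)cc(O[Si](C(C)C)(C(C)C)C(C)C)cc1OC)[C@H](O[Si](C)(C)C(C)(C)C)C2 | intermediate
20 | (6R,7S)-6-hydroxy-7-methyl-8-oxo-3-[(E)-prop-1-en-1-yl]-5,6,7,8-tetrahydro-1H-isochromen-7-yl 4-hydroxy-2-methoxy-6-methylbenzoate (CNP0187389.3) | C/C=C/C1=CC2=C(CO1)C(=O)[C@@](C)(OC(=O)c1c(C)cc(O)cc1OC)[C@H](O)C2 | target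

## Step count and risks

Total step count: 13. Longest linear sequence: 9 steps (steps 1, 2, 3, 4, 8, 9, 11, 12, 13, from (R)-carvone).

The three steps most likely to fail:

**Step 2 (epoxide hydrolysis).** It may be slow, may rearrange, or may open at the secondary carbon, which would lead into the enantiomeric series. The fallback sets out from 2 and comes back at 4. Epoxide 2 is opened reductively at the α-carbon with (PhSe)2/NaBH4/AcOH in EtOH, which keeps the C-3 oxygen configuration, to give (3R,5R)-3-hydroxy-2-methyl-5-(prop-1-en-2-yl)cyclohexan-1-one F1. Silylation (TBSCl, imidazole, DMF) gives the silyl ether (3R,5R)-3-[(tert-butyldimethylsilyl)oxy]-2-methyl-5-(prop-1-en-2-yl)cyclohexan-1-one F2. TMSCl/NaI/Et3N in MeCN gives the more substituted enol ether tert-butyldimethyl{[(1R,5R)-2-methyl-5-(prop-1-en-2-yl)-3-(trimethylsilyloxy)cyclohex-2-en-1-yl]oxy}silane F3. Rubottom oxidation with dimethyldioxirane at −78 °C, anti to the pseudoaxial silyloxy group, then citric acid/MeOH gives 4. The tertiary carbinol is thus set by the adjacent centre instead of by the regiochemistry of the opening.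

**Step 8 (esterification of a tertiary α-ketol with a 2,6-disubstituted benzoyl donor).** The fallback sets out from 6 and comes back at 12. Commercial orsellinic acid is converted with acetone/TFAA/TFA into 7-hydroxy-2,2,5-trimethyl-4H-1,3-benzodioxin-4-one F4. TIPSCl/imidazole gives 2,2,5-trimethyl-7-[(triisopropylsilyl)oxy]-4H-1,3-benzodioxin-4-one F5. The sodium alkoxide of 6 (NaHMDS, THF, −78 → 0 °C) opens the planar, less shielded dioxinone carbonyl with loss of acetone to give the salicylate (1S,6R)-6-[(tert-butyldimethylsilyl)oxy]-1-methyl-2-oxocyclohex-3-en-1-yl 2-hydroxy-6-methyl-4-[(triisopropylsilyl)oxy]benzoate F6. O-methylation of the free phenol (TMSCHN2, MeOH/toluene) gives 12.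

**Step 12 (dehydrogenation and electrocyclisation).** Over-oxidation, or a dienone that does not reach the (Z)-geometry, would stall it. The fallback sets out from 17 and comes back at 19. PPTS or a trace of DBU in CH2Cl2 closes the enol oxygen of the side-chain ketone onto the exocyclic methylene (oxa-Michael) to give (6R,7S)-6-[(tert-butyldimethylsilyl)oxy]-7-methyl-8-oxo-3-[(E)-prop-1-en-1-yl]-4a,5,6,7,8,8a-hexahydro-1H-isochromen-7-yl 2-methoxy-6-methyl-4-[(triisopropylsilyl)oxy]benzoate F7. TMSOTf/Et3N enolises the ring ketone in the only possible direction to give the silyl dienol ether (6R,7S)-6-[(tert-butyldimethylsilyl)oxy]-7-methyl-3-[(E)-prop-1-en-1-yl]-8-(trimethylsilyloxy)-4a,5,6,7-tetrahydro-1H-isochromen-7-yl 2-methoxy-6-methyl-4-[(triisopropylsilyl)oxy]benzoate F8. DDQ/2,6-lutidine in CH2Cl2 at 0 °C removes the doubly allylic 4a-hydride, and loss of the silyl group gives 19.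

## Further compounds

F1 | step 2 | (3R,5R)-3-hydroxy-2-methyl-5-(prop-1-en-2-yl)cyclohexan-1-one (C-2 epimers) | O=C1C(C)[C@H](O)C[C@@H](C(C)=C)C1
F2 | step 2 | (3R,5R)-3-[(tert-butyldimethylsilyl)oxy]-2-methyl-5-(prop-1-en-2-yl)cyclohexan-1-one (C-2 epimers) | O=C1C(C)[C@H](O[Si](C)(C)C(C)(C)C)C[C@@H](C(C)=C)C1
F3 | step 2 | tert-butyldimethyl{[(1R,5R)-2-methyl-5-(prop-1-en-2-yl)-3-(trimethylsilyloxy)cyclohex-2-en-1-yl]oxy}silane | C[Si](C)(C)OC1=C(C)[C@H](O[Si](C)(C)C(C)(C)C)C[C@@H](C(C)=C)C1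
F4 | step 8 | 7-hydroxy-2,2,5-trimethyl-4H-1,3-benzodioxin-4-one | CC1(C)OC(=O)c2c(C)cc(O)cc2O1
F5 | step 8 | 2,2,5-trimethyl-7-[(triisopropylsilyl)oxy]-4H-1,3-benzodioxin-4-one | CC1(C)OC(=O)c2c(C)cc(O[Si](C(C)C)(C(C)C)C(C)C)cc2O1
F6 | step 8 | (1S,6R)-6-[(tert-butyldimethylsilyl)oxy]-1-methyl-2-oxocyclohex-3-en-1-yl 2-hydroxy-6-methyl-4-[(triisopropylsilyl)oxy]benzoate | O=C1[C@@](C)(OC(=O)c2c(C)cc(O[Si](C(C)C)(C(C)C)C(C)C)cc2O)[C@H](O[Si](C)(C)C(C)(C)C)CC=C1
F7 | step 12 | (6R,7S)-6-[(tert-butyldimethylsilyl)oxy]-7-methyl-8-oxo-3-[(E)-prop-1-en-1-yl]-4a,5,6,7,8,8a-hexahydro-1H-isochromen-7-yl 2-methoxy-6-methyl-4-[(triisopropylsilyl)oxy]benzoate (ring-fusion epimers) | C/C=C/C1=CC2C(CO1)C(=O)[C@@](C)(OC(=O)c1c(C)cc(O[Si](C(C)C)(C(C)C)C(C)C)cc1OC)[C@H](O[Si](C)(C)C(C)(C)C)C2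
F8 | step 12 | (6R,7S)-6-[(tert-butyldimethylsilyl)oxy]-7-methyl-3-[(E)-prop-1-en-1-yl]-8-(trimethylsilyloxy)-4a,5,6,7-tetrahydro-1H-isochromen-7-yl 2-methoxy-6-methyl-4-[(triisopropylsilyl)oxy]benzoate | C/C=C/C1=CC2C(=C(O[Si](C)(C)C)[C@@](C)(OC(=O)c3c(C)cc(O[Si](C(C)C)(C(C)C)C(C)C)cc3OC)[C@H](O[Si](C)(C)C(C)(C)C)C2)CO1
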